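The easy step came first: the starting material, at 0.32 M against 0.352 M of reagent, was the limiting reagent in both flasks.

- zeta: starting material 0.32 M; reagent 0.352 M; temperature 110 °C; time 8.0 min
- alpha: starting material 0.32 M; reagent 0.352 M; temperature 135 °C; time 8.0 min

    starting material ⇌ tight pair (K1 = 4.4 × 10⁻⁴, k1 = 0.0014 s⁻¹, Ea1 = 116 kJ mol⁻¹, ΔH1 = 18.0 kJ mol⁻¹)
    tight pair ⇌ loose pair (K2 = 1.4, k2 = 4.4 s⁻¹, Ea2 = 92.0 kJ mol⁻¹, ΔH2 = −6.00 kJ mol⁻¹)
    reagent + tight pair → target (k3 = 3.5 M⁻¹ s⁻¹, Ea3 = 57.0 kJ mol⁻¹)
    reagent + loose pair → isomer of the product (k4 = 5.1 M⁻¹ s⁻¹, Ea4 = 65.0 kJ mol⁻¹)
    reagent ⇌ dormant form (K5 = 0.36, k5 = 0.0030 s⁻¹, Ea5 = 104 kJ mol⁻¹, ΔH5 = −69.0 kJ mol⁻¹)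
    (constants at 110 °C)

- at 110 °C the constants are as listed, elsewhere as the activation energies and enthalpies make them

- which flask leads in amount of target, in percent of the starting material charged ("all alike" within 1.5 percentage points) (zeta / alpha / all alike)
- how much target is there at the end, in percent of the starting material charged: zeta
- how much target is there at the end, in percent of the starting material charged: alpha

In zeta the tight pair relaxes against the starting material with a half-life of 0.218 s by that step alone, and against the loose pair with one of 0.0919 s, both far shorter than the 8.0 min of the run, so I held the pairs at steady state. In zeta the reagent relaxes against its dormant form with a half-life of 1.02 min by that step alone, shorter than the run, so I split the charge by the equilibrium constant, which gave 0.259 M of free reagent, and I kept that estimate through the run. A tight pair in zeta was then captured at 2.21 s⁻¹, counting the way through the loose pair with its return, while it fell back to starting material at 3.18 s⁻¹.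

Those two figures are close, so I solved both ends. If capture won outright, starting material drained at 0.084 min⁻¹; if return won outright, the pairs stood in equilibrium with it and it drained at 0.0583 min⁻¹. The steady-state algebra joins the ends like resistances in series and gave 0.0344 min⁻¹ for zeta, lower than either end. This is the drain constant, the reciprocal of the summed reciprocals of the two ends. On it I reckoned 75.9% of the starting material left in zeta. Target takes the direct share of capture, 41.0%, so I reckoned 9.87% of target.

In alpha the rate constant for the passing of starting material into tight pair is 0.781 min⁻¹, the upper end of the drain, set against a run of 8.0 min, so I distrusted the opening reagent and took 0.175 M of free reagent, halfway between the opening estimate and the estimate at full conversion. Capture came to 5.22 s⁻¹ and the drain constant to 0.156 min⁻¹. On that I reckoned 28.7% of the starting material left in alpha, and a target share of 35.2% gave 25.1% of target, so I put alpha ahead.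

The forecast also chose alpha, with 9.3% for zeta and 26% for alpha, lower than my zeta figure and higher than my alpha one; its stated ground for the higher conversion in alpha was that “the dormant reservoir shrinks”.

The simulation gave alpha, with 9.49% of target in zeta and 25.7% in alpha.

Zeta read later, at 30 min, took the same reckoning. In zeta free reagent stood at 57.2% of its charge at 8.00 min and at 35.2% at 30.0 min, a mean of 0.163 M, which put capture at 1.49 s⁻¹ and the drain constant at 0.0268 min⁻¹, lower than the earlier 0.0344 min⁻¹. Starting from 76.7%, I reckoned 42.5% of the starting material left, and with a target share of 38.3% I reckoned target going from 9.49% to 22.6%. The later reading of zeta held 43.2% of starting material and 22.3% of target.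

Its constants come from no measurement; the rest is arithmetic.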